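Amounts first: in this closed, stirred flask the starting material and its partner react to give the target, and per unit of starting material you charge 0.600 of partner, the smaller charge.

| flask | starting material | partner | remark | time |
|---|---|---|---|---|
| delta | 1 M | 0.60 M | the very flask that is asked about, followed so far |  |
| flask | 1.0 M | 0.600 M |  | 2.5 d |

delta run (percent of the starting material charged): time / h: target / % = 8.00: 8.0; 15.0: 12.4; 25.0: 15.3; 30.0: 16.0; 40.0: 17.4; 48.0: 18.4; 60.0: 18.5

(each reading ± 0.3 percentage points)

- dawn: change nothing and wait 2.5 d more
- dusk: at 2.5 d add starting material, 50.0% of the amount charged, then wait 2.5 d
- winter: at 2.5 d add partner, 100% of the amount charged, then wait 2.5 d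
- autumn: at 2.5 d take out 90% of the target then present, then wait 2.5 d

- target that was removed still counts
- additions bring no volume worth counting

1. target, in percent of the starting material first charged, at 2.5 d
2. the remedy with the largest gain of target, or "none" below 2 percentage points (dawn / dusk / winter / autumn / none)
3. target present, with what was taken out counted in, in percent of the starting material first charged, after dawn
4. target present, with what was taken out counted in, in percent of the starting material first charged, after winter

Read the delta run, which is this flask followed so far, from the top down. The target gains 4.4 percentage points between 8.00 h and 15.0 h, but between 48.0 h and 60.0 h it gains 0.1 points, less than the scatter of 0.3 points. So the last row, 18.5%, is my value for now, and it lies far below the partner's charge.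

Ask what the end state must be. I assume, though these readings do not show it, that the run stops when the limiting reagent is used up, and that each unit of it gives a fixed amount of target. That amount, the target share, is the last reading of the target divided by the smaller charge, 30.8%, and as a reading it carries their scatter.

Waiting, adding starting material and taking out target leave the partner's charge unchanged, so this rule gives them no gain. Winter raises the partner to 1.20 of the first charge, above the starting material, so the starting material becomes the smaller charge. The rule then gives 30.8%, a gain of 12 points against the margin of 2 points, and I choose winter.

The forecast grounds itself otherwise: “something has stopped it other than running out of reagent”. It gives 18.6% for now (18.2% to 19%), 18.9% after dawn (18.4% to 19.8%), and winter as the best remedy, with 32.5% after it (20% to 35%), higher than my figure.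

The flask gives 18.8% now. The gains are 0.95 points for dawn, 1 point for dusk, 0.95 points for autumn and 12 points for winter, so the answer is winter, with 19.8% after dawn and 31.1% after winter.

    starting material ⇌ tight pair (K = 5.70 × 10⁻⁴, k = 0.180 h⁻¹)
    tight pair ⇌ loose pair (K = 1.00, k = 190 h⁻¹)
    partner + tight pair → target (k = 50.0 M⁻¹ h⁻¹)
    partner + loose pair → isomer of the product (k = 120 M⁻¹ h⁻¹)

At 60.0 h the flask still holds 5.87% of its partner's charge, beside 18.8% of target and 37.7% of isomer of the product, both in percent of the starting material charged, and the target share gave 30.8% for winter where the flask gave 31.1%. Now take the neighbouring flask charged with 1.7 M of starting material, its partner charge held at 0.600 M, which there makes 0.353 equiv. The target share gives 10.9% of that flask's starting material charged, and that flask gives 11.7% at 60.0 h, with 0.17% of its partner's charge left.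

The earlier runs and the new flask are calculated on assumed constants.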